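Rings B and D are one and the same pentasubstituted hydroquinone: para oxygens on C1 (to ring A or E) and C4 (to ring C), ring G or H on C2, hydroxyls on C3 and C5, hydrogen on C6. The route builds this arene once by thermal ring expansion of a squarate-derived cyclobutenone, which closes the C1–C6 bond with ring G already on C2 and all four oxygens in place. The precursor is a 2-aryl-3-isopropoxy-4-(1-ethoxyvinyl)cyclobutenone whose C4 oxygen is capped as a methoxymethyl ether, so that only the C1 hydroxyl emerges free. Ether couplings mediated by CuI or Cu(OAc)2 then attach ring A and a ring C/F dibromide, and BBr3 frees all nineteen hydroxyls.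

Key step: step 3

Remark on the chemistry: the target has no stereocentre and no configurationally defined axis (rings G and H are symmetric rotors), so only constitution is controlled; the single stereocentre of the cyclobutenone intermediates is formed racemic and disappears again. 2-Iodo-1,3,5-trimethoxybenzene, 2-chloro-1,3-dimethoxybenzene and 2,6-dibromo-4-methoxyphenol are assumed to be purchasable.

Step 1
Reactants: 1 diisopropyl squarate; 2 1,3,5-trimethoxybenzene
Product: 5 3-isopropoxy-4-(2,4,6-trimethoxyphenyl)cyclobut-3-ene-1,2-dione, via 2,4,6-trimethoxyphenyllithium 3 (not isolated), via hydroxycyclobutenone adduct 4 (not isolated)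
Conditions: 2, n-BuLi, THF, 0 °C → rt; then 1, THF, −78 °C; aq NH4Cl; crude 4, 12 M HCl (cat.), CH2Cl2, rt
Reagents that add atoms: water, O (supplies the new carbonyl oxygen while the carbinol oxygen of 4 leaves as water)
Why: Ortho-lithiation of 2 between two methoxy groups, 1,2-addition of the aryllithium to one squarate carbonyl and acid-promoted allylic transposition with loss of isopropanol is the standard entry to 3-alkoxy-4-arylcyclobutenediones; the carbinol centre of 4 is racemic and is destroyed in the same step.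

Step 2
Reactants: 5 3-isopropoxy-4-(2,4,6-trimethoxyphenyl)cyclobut-3-ene-1,2-dione; 6 ethyl vinyl ether
Product: 9 racemic 4-(1-ethoxyvinyl)-3-isopropoxy-4-(methoxymethoxy)-2-(2,4,6-trimethoxyphenyl)cyclobut-2-en-1-one, via 1-ethoxyvinyllithium 7 (not isolated), via lithium alkoxide 8 (not isolated)
Conditions: 6 (excess), t-BuLi, THF, −78 → 0 °C; then 5, THF, −78 °C; then MOMCl, DMPU, −78 → 0 °C; aq NaHCO3
Reagents that add atoms: chloromethyl methyl ether (MOMCl), COCCl
Why: The alpha-lithiated vinyl ether adds 1,2 to the ketone-like carbonyl next to the isopropoxy-bearing carbon (the other carbonyl is a vinylogous ester and is shielded by the aryl group), and Williamson-type O-alkylation of the resulting alkoxide caps the carbinol; the new quaternary centre is formed without control (racemic), which is irrelevant because it becomes sp2 in step 3.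

Step 3
Reactants: 9 racemic 4-(1-ethoxyvinyl)-3-isopropoxy-4-(methoxymethoxy)-2-(2,4,6-trimethoxyphenyl)cyclobut-2-en-1-one
Product: 12 5-ethoxy-3-isopropoxy-4-(methoxymethoxy)-2-(2,4,6-trimethoxyphenyl)phenol, via dienylketene 10 (not isolated), via cyclohexadienone 11 (not isolated)
Conditions: toluene (degassed, 0.02 M), 110 °C, Ar
Reagents that add atoms: none
Why: Heating cleaves the carbonyl–carbinol bond of the four-membered ring by conrotatory 4π electrocyclic opening, in which the oxygen substituent on C4 turns outward and the 1-ethoxyvinyl group inward, giving the (Z)-dienylketene 10. Disrotatory 6π electrocyclization then joins the ketene carbon (C1 of ring B) to the vinyl CH2 (C6), closing the six-membered ring B, and enolization of cyclohexadienone 11 aromatizes it. This is the Moore–Liebeskind ring expansion of 4-alkenyl-4-oxycyclobutenones, used here in its O-protected form, which delivers a monoprotected hydroquinone. No stereocentre is created and the racemic centre of 9 is lost. The regiochemistry (ring G on C2 between the new phenol and the isopropoxy group, the capped oxygen para to the free hydroxyl) is already fixed by the constitution of 9; the only selectivity the step itself needs, inward rotation of the vinyl group, follows from the strong outward preference of the oxygen donor on C4.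

Step 4
Reactants: 12 5-ethoxy-3-isopropoxy-4-(methoxymethoxy)-2-(2,4,6-trimethoxyphenyl)phenol; 13 2-iodo-1,3,5-trimethoxybenzene
Product: 14 1-ethoxy-3-isopropoxy-2-(methoxymethoxy)-4-(2,4,6-trimethoxyphenyl)-5-(2,4,6-trimethoxyphenoxy)benzene
Conditions: CuI (20 mol %), picolinic acid (40 mol %), K3PO4, DMSO, 100 °C, Ar
Reagents that add atoms: none
Why: Ullmann-type O-arylation with the CuI/picolinic acid system is suited to ortho-substituted, electron-rich aryl iodides, and the C1 hydroxyl is the only free hydroxyl of 12, so no site selectivity is needed and the acetal is inert to base.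

Step 5
Reactants: 14 1-ethoxy-3-isopropoxy-2-(methoxymethoxy)-4-(2,4,6-trimethoxyphenyl)-5-(2,4,6-trimethoxyphenoxy)benzene
Product: 15 6-ethoxy-2-isopropoxy-3-(2,4,6-trimethoxyphenyl)-4-(2,4,6-trimethoxyphenoxy)phenol
Conditions: HCl (3 M in MeOH), THF, 45 °C
Reagents that add atoms: none
Why: Acid-catalysed acetal exchange removes the aryl methoxymethyl ether, methanol trapping the methoxymethyl cation as dimethoxymethane so that the electron-rich rings are not alkylated, while alkyl aryl and diaryl ethers are untouched.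

Step 6
Reactants: 16 2-chloro-1,3-dimethoxybenzene
Product: 18 (4-chloro-3,5-dimethoxyphenyl)boronic acid, via pinacol boronate 17 (not isolated)
Conditions: B2pin2, [Ir(OMe)(cod)]2 (1.5 mol %), 4,4'-di-tert-butyl-2,2'-bipyridine, THF, 80 °C; then NaIO4, 1 M HCl, THF/H2O, rt
Reagents that add atoms: bis(pinacolato)diboron, CC1(C)OB(OC1(C)C)B1OC(C)(C)C(C)(C)O1; water, O
Why: C–H borylation with [Ir(OMe)(cod)]2 is sterically governed and reaches only C5, the one C–H with no ortho substituent, and periodate cleaves the pinacol ester in the same pot to the boronic acid without touching the aryl chloride.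

Step 7
Reactants: 18 (4-chloro-3,5-dimethoxyphenyl)boronic acid; 19 2,6-dibromo-4-methoxyphenol
Product: 20 1,3-dibromo-2-(4-chloro-3,5-dimethoxyphenoxy)-5-methoxybenzene
Conditions: Cu(OAc)2 (2 equiv), pyridine, Et3N, 4 Å MS, CH2Cl2, dry air, rt
Reagents that add atoms: none
Why: Chan–Lam–Evans oxidative coupling of an arylboronic acid with a phenol runs at room temperature, is established for 2,6-dihalophenols, and leaves the two C–Br bonds and the C–Cl bond intact for the next step.

Step 8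
Reactants: 15 6-ethoxy-2-isopropoxy-3-(2,4,6-trimethoxyphenyl)-4-(2,4,6-trimethoxyphenoxy)phenol (2.4 equiv); 20 1,3-dibromo-2-(4-chloro-3,5-dimethoxyphenoxy)-5-methoxybenzene
Product: 22 2-chloro-5-{2,6-bis[6-ethoxy-2-isopropoxy-3-(2,4,6-trimethoxyphenyl)-4-(2,4,6-trimethoxyphenoxy)phenoxy]-4-methoxyphenoxy}-1,3-dimethoxybenzene, via monoether bromide 21 (not isolated)
Conditions: CuI (40 mol %), picolinic acid (80 mol %), K3PO4, DMSO, 110 °C, Ar
Reagents that add atoms: none
Why: Twofold Ullmann-type O-arylation with the ligand system developed for hindered phenols and ortho-substituted aryl halides; the two C–Br bonds react, the shielded electron-rich C–Cl bond of ring F does not, and the phenoxide of 15 is the only nucleophile present.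

Step 9
Reactants: 22 the fully alkylated precursor named in step 8
Product: 23 2-chloro-5-{2,6-bis[2,6-dihydroxy-3-(2,4,6-trihydroxyphenyl)-4-(2,4,6-trihydroxyphenoxy)phenoxy]-4-hydroxyphenoxy}benzene-1,3-diol (CNP0275555.0)
Conditions: BBr3 (large excess), CH2Cl2, −78 °C → rt, Ar; then H2O, 0 °C; reversed-phase purification under Ar
Reagents that add atoms: none
Why: BBr3 cleaves methyl, ethyl and isopropyl aryl ethers through aryloxyboranes and alkyl bromides but leaves diaryl ethers, biaryl bonds and the aryl chloride alone, and hydrolysis releases the nineteen phenols.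

Compound list
1 | diisopropyl squarate (3,4-diisopropoxycyclobut-3-ene-1,2-dione) | CC(C)OC1=C(OC(C)C)C(=O)C1=O | starting material
2 | 1,3,5-trimethoxybenzene | COc1cc(OC)cc(OC)c1 | starting material
3 | 2,4,6-trimethoxyphenyllithium | [Li]c1c(OC)cc(OC)cc1OC | intermediate
4 | racemic 4-hydroxy-2,3-diisopropoxy-4-(2,4,6-trimethoxyphenyl)cyclobut-2-en-1-one | O=C1C(OC(C)C)=C(OC(C)C)C1(O)c1c(OC)cc(OC)cc1OC | intermediate
5 | 3-isopropoxy-4-(2,4,6-trimethoxyphenyl)cyclobut-3-ene-1,2-dione | O=C1C(=O)C(OC(C)C)=C1c1c(OC)cc(OC)cc1OC | intermediate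
6 | ethyl vinyl ether | C=COCC | starting material
7 | 1-ethoxyvinyllithium | [Li]C(=C)OCC | intermediate
8 | racemic lithium 1-(1-ethoxyvinyl)-2-isopropoxy-4-oxo-3-(2,4,6-trimethoxyphenyl)cyclobut-2-en-1-olate | [Li]OC1(C(OCC)=C)C(=O)C(c2c(OC)cc(OC)cc2OC)=C1OC(C)C | intermediate
9 | racemic 4-(1-ethoxyvinyl)-3-isopropoxy-4-(methoxymethoxy)-2-(2,4,6-trimethoxyphenyl)cyclobut-2-en-1-one | O=C1C(c2c(OC)cc(OC)cc2OC)=C(OC(C)C)C1(OCOC)C(OCC)=C | intermediate
10 | (3Z)-5-ethoxy-3-isopropoxy-4-(methoxymethoxy)-2-(2,4,6-trimethoxyphenyl)hexa-1,3,5-trien-1-one | O=C=C(c1c(OC)cc(OC)cc1OC)/C(OC(C)C)=C(/OCOC)C(OCC)=C | intermediate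
11 | 5-ethoxy-3-isopropoxy-4-(methoxymethoxy)-2-(2,4,6-trimethoxyphenyl)cyclohexa-2,4-dien-1-one | O=C1CC(OCC)=C(OCOC)C(OC(C)C)=C1c1c(OC)cc(OC)cc1OC | intermediate
12 | 5-ethoxy-3-isopropoxy-4-(methoxymethoxy)-2-(2,4,6-trimethoxyphenyl)phenol | Oc1cc(OCC)c(OCOC)c(OC(C)C)c1-c1c(OC)cc(OC)cc1OC | intermediate
13 | 2-iodo-1,3,5-trimethoxybenzene | COc1cc(OC)c(I)c(OC)c1 | starting material
14 | 1-ethoxy-3-isopropoxy-2-(methoxymethoxy)-4-(2,4,6-trimethoxyphenyl)-5-(2,4,6-trimethoxyphenoxy)benzene | COc1cc(OC)c(Oc2cc(OCC)c(OCOC)c(OC(C)C)c2-c2c(OC)cc(OC)cc2OC)c(OC)c1 | intermediate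
15 | 6-ethoxy-2-isopropoxy-3-(2,4,6-trimethoxyphenyl)-4-(2,4,6-trimethoxyphenoxy)phenol | COc1cc(OC)c(Oc2cc(OCC)c(O)c(OC(C)C)c2-c2c(OC)cc(OC)cc2OC)c(OC)c1 | intermediate
16 | 2-chloro-1,3-dimethoxybenzene | COc1cccc(OC)c1Cl | starting material
17 | 2-(4-chloro-3,5-dimethoxyphenyl)-4,4,5,5-tetramethyl-1,3,2-dioxaborolane | COc1cc(B2OC(C)(C)C(C)(C)O2)cc(OC)c1Cl | intermediate
18 | (4-chloro-3,5-dimethoxyphenyl)boronic acid | COc1cc(B(O)O)cc(OC)c1Cl | intermediate
19 | 2,6-dibromo-4-methoxyphenol | COc1cc(Br)c(O)c(Br)c1 | starting material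
20 | 1,3-dibromo-2-(4-chloro-3,5-dimethoxyphenoxy)-5-methoxybenzene | COc1cc(Br)c(Oc2cc(OC)c(Cl)c(OC)c2)c(Br)c1 | intermediate
21 | 2-chloro-5-{2-bromo-6-[6-ethoxy-2-isopropoxy-3-(2,4,6-trimethoxyphenyl)-4-(2,4,6-trimethoxyphenoxy)phenoxy]-4-methoxyphenoxy}-1,3-dimethoxybenzene | COc1cc(Br)c(Oc2cc(OC)c(Cl)c(OC)c2)c(Oc2c(OCC)cc(Oc3c(OC)cc(OC)cc3OC)c(-c3c(OC)cc(OC)cc3OC)c2OC(C)C)c1 | intermediate
22 | 2-chloro-5-{2,6-bis[6-ethoxy-2-isopropoxy-3-(2,4,6-trimethoxyphenyl)-4-(2,4,6-trimethoxyphenoxy)phenoxy]-4-methoxyphenoxy}-1,3-dimethoxybenzene | COc1cc(OC)c(Oc2cc(OCC)c(Oc3cc(OC)cc(Oc4c(OCC)cc(Oc5c(OC)cc(OC)cc5OC)c(-c5c(OC)cc(OC)cc5OC)c4OC(C)C)c3Oc3cc(OC)c(Cl)c(OC)c3)c(OC(C)C)c2-c2c(OC)cc(OC)cc2OC)c(OC)c1 | intermediate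
23 | 2-chloro-5-{2,6-bis[2,6-dihydroxy-3-(2,4,6-trihydroxyphenyl)-4-(2,4,6-trihydroxyphenoxy)phenoxy]-4-hydroxyphenoxy}benzene-1,3-diol (CNP0275555.0) | Oc1cc(O)c(Oc2cc(O)c(Oc3cc(O)cc(Oc4c(O)cc(Oc5c(O)cc(O)cc5O)c(-c5c(O)cc(O)cc5O)c4O)c3Oc3cc(O)c(Cl)c(O)c3)c(O)c2-c2c(O)cc(O)cc2O)c(O)c1 | target

Total step count: 9. Longest linear sequence: 7 (steps 1, 2, 3, 4, 5, 8, 9); steps 6 and 7 form the ring C/F branch.

Steps most likely to fail

Step 8. The second C–O bond formation may stall at the monoether stage, with hydrodebromination of the remaining C–Br bond competing, because both partners carry ortho substituents at a crowded CuI-derived intermediate. The fallback replaces the Ullmann coupling by nucleophilic aromatic substitution; it sets out from 15 and returns at 22. Phenol 15 (2.2 equiv) is heated with 2,6-difluoro-4-methoxybenzaldehyde (COc1cc(F)c(C=O)c(F)c1) and Cs2CO3 in DMSO at 120 °C, where twofold displacement of fluoride ortho to the formyl group should give 2,6-bis[6-ethoxy-2-isopropoxy-3-(2,4,6-trimethoxyphenyl)-4-(2,4,6-trimethoxyphenoxy)phenoxy]-4-methoxybenzaldehyde F1. Baeyer–Villiger oxidation (mCPBA, NaHCO3, CH2Cl2, 0 °C) converts the formyl group into the corresponding 2,6-bis(aryloxy)-4-methoxyphenyl formate F2. Methanolysis (K2CO3, MeOH) gives 2,6-bis[6-ethoxy-2-isopropoxy-3-(2,4,6-trimethoxyphenyl)-4-(2,4,6-trimethoxyphenoxy)phenoxy]-4-methoxyphenol F3. Chan–Lam–Evans coupling of this phenol with boronic acid 18 (Cu(OAc)2, pyridine, 4 Å MS, CH2Cl2, air) then installs ring F and gives 22.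

Step 4. Coupling may be slow and deiodination of 13 may dominate, since the aryl iodide is electron-rich and flanked by two methoxy groups. The fallback brings ring A in as an electron-poor fluoroarene and adds its para oxygen afterwards; it sets out from 12 and returns at 14. Phenol 12 is heated with 4-fluoro-3,5-dimethoxybenzaldehyde (COc1cc(C=O)cc(OC)c1F) and Cs2CO3 in DMSO at 130 °C to give 4-[5-ethoxy-3-isopropoxy-4-(methoxymethoxy)-2-(2,4,6-trimethoxyphenyl)phenoxy]-3,5-dimethoxybenzaldehyde F4. Buffered Baeyer–Villiger oxidation (mCPBA, NaHCO3, CH2Cl2) gives 4-[5-ethoxy-3-isopropoxy-4-(methoxymethoxy)-2-(2,4,6-trimethoxyphenyl)phenoxy]-3,5-dimethoxyphenyl formate F5. K2CO3 in MeOH gives 4-[5-ethoxy-3-isopropoxy-4-(methoxymethoxy)-2-(2,4,6-trimethoxyphenyl)phenoxy]-3,5-dimethoxyphenol F6, and methylation (MeI, K2CO3, acetone) gives 14.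

Step 2. O-Alkylation of the hindered tertiary lithium alkoxide may remain incomplete, and the enol ether may hydrolyse if acid is liberated during the capture. The fallback separates C–C bond formation from protection; it sets out from 5 and 6 and returns at 9. Alkoxide 8 is protonated with aq NH4Cl to give racemic 4-(1-ethoxyvinyl)-4-hydroxy-3-isopropoxy-2-(2,4,6-trimethoxyphenyl)cyclobut-2-en-1-one F7, which is isolated on Et3N-deactivated silica. The neutral alcohol is then alkylated with MOMCl, i-Pr2NEt and NaI (cat.) in CH2Cl2 at rt, through iodomethyl methyl ether formed in the flask, to give 9.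

Further compounds
F1 | step 8 | 2,6-bis[6-ethoxy-2-isopropoxy-3-(2,4,6-trimethoxyphenyl)-4-(2,4,6-trimethoxyphenoxy)phenoxy]-4-methoxybenzaldehyde | COc1cc(Oc2c(OCC)cc(Oc3c(OC)cc(OC)cc3OC)c(-c3c(OC)cc(OC)cc3OC)c2OC(C)C)c(C=O)c(Oc2c(OCC)cc(Oc3c(OC)cc(OC)cc3OC)c(-c3c(OC)cc(OC)cc3OC)c2OC(C)C)c1
F2 | step 8 | 2,6-bis[6-ethoxy-2-isopropoxy-3-(2,4,6-trimethoxyphenyl)-4-(2,4,6-trimethoxyphenoxy)phenoxy]-4-methoxyphenyl formate | COc1cc(Oc2c(OCC)cc(Oc3c(OC)cc(OC)cc3OC)c(-c3c(OC)cc(OC)cc3OC)c2OC(C)C)c(OC=O)c(Oc2c(OCC)cc(Oc3c(OC)cc(OC)cc3OC)c(-c3c(OC)cc(OC)cc3OC)c2OC(C)C)c1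
F3 | step 8 | 2,6-bis[6-ethoxy-2-isopropoxy-3-(2,4,6-trimethoxyphenyl)-4-(2,4,6-trimethoxyphenoxy)phenoxy]-4-methoxyphenol | COc1cc(Oc2c(OCC)cc(Oc3c(OC)cc(OC)cc3OC)c(-c3c(OC)cc(OC)cc3OC)c2OC(C)C)c(O)c(Oc2c(OCC)cc(Oc3c(OC)cc(OC)cc3OC)c(-c3c(OC)cc(OC)cc3OC)c2OC(C)C)c1
F4 | step 4 | 4-[5-ethoxy-3-isopropoxy-4-(methoxymethoxy)-2-(2,4,6-trimethoxyphenyl)phenoxy]-3,5-dimethoxybenzaldehyde | COc1cc(C=O)cc(OC)c1Oc1cc(OCC)c(OCOC)c(OC(C)C)c1-c1c(OC)cc(OC)cc1OC
F5 | step 4 | 4-[5-ethoxy-3-isopropoxy-4-(methoxymethoxy)-2-(2,4,6-trimethoxyphenyl)phenoxy]-3,5-dimethoxyphenyl formate | COc1cc(OC=O)cc(OC)c1Oc1cc(OCC)c(OCOC)c(OC(C)C)c1-c1c(OC)cc(OC)cc1OC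
F6 | step 4 | 4-[5-ethoxy-3-isopropoxy-4-(methoxymethoxy)-2-(2,4,6-trimethoxyphenyl)phenoxy]-3,5-dimethoxyphenol | COc1cc(O)cc(OC)c1Oc1cc(OCC)c(OCOC)c(OC(C)C)c1-c1c(OC)cc(OC)cc1OC
F7 | step 2 | racemic 4-(1-ethoxyvinyl)-4-hydroxy-3-isopropoxy-2-(2,4,6-trimethoxyphenyl)cyclobut-2-en-1-one | O=C1C(c2c(OC)cc(OC)cc2OC)=C(OC(C)C)C1(O)C(OCC)=C
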